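The central dimethoxy ring is built, not bought. Its two oxygens sit meta (C3, C5), which marks it as a masked cyclohexane-1,3-dione. Its congested C1(arylethyl)–C2(benzyl) edge can therefore be forged while both carbons are still tetrahedral. Cutting C1–C2 and C3–C4 gives an (E)-enone bearing the 3-benzyloxyphenethyl chain on its β-carbon and a dimethyl malonate already carrying the 4-benzyloxybenzyl group. Methoxide unites the two in one operation, conjugate addition followed by Claisen ring closure, and so places all four ring substituents without any regiochemical choice. Ester removal, iodine–methanol aromatisation with a capping methylation, and hydrogenolysis complete the achiral target.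

Key step: step 6

Remark: the target has no stereocentre and no stereogenic double bond, so it is achiral and there is no enantiomer to select; the name is read as gymconopin D.

Step 1
Reactants: 1 3-(3-hydroxyphenyl)propanoic acid
Product: 2 3-(3-hydroxyphenyl)propan-1-ol
Conditions: BH3·THF (2.5 equiv), THF, 0 °C to rt; MeOH quench, aqueous work-up
Reagents that add atoms: none
Why: Chemoselective borane reduction of a carboxylic acid through its acyloxyborane; the phenol only ties up hydride as an aryl borate, which the quench and work-up release.

Step 2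
Reactants: 2 3-(3-hydroxyphenyl)propan-1-ol
Product: 3 3-[3-(benzyloxy)phenyl]propan-1-ol
Conditions: BnBr (1.05 equiv), K2CO3, acetone, reflux
Reagents that add atoms: benzyl bromide BrCc1ccccc1
Why: Williamson ether synthesis in which carbonate ionises only the phenol and leaves the primary alcohol unalkylated, so no benzyl ester is made and no benzyl alcohol reaches the oxidation–olefination, where it would end up as a competing enone.

Step 3
Reactants: 3 3-[3-(benzyloxy)phenyl]propan-1-ol; 4 1-(triphenylphosphoranylidene)propan-2-one
Product: 6 (E)-6-[3-(benzyloxy)phenyl]hex-3-en-2-one, via 3-[3-(benzyloxy)phenyl]propanal 5 (not isolated)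
Conditions: TEMPO (10 mol %), PhI(OAc)2 (1.1 equiv), CH2Cl2, rt; aq NaHCO3 wash; then 4 (1.3 equiv) added to the dried solution, rt to 40 °C
Reagents that add atoms: none
Why: The oxoammonium (TEMPO/BAIB) oxidation stops at aldehyde 5, and Wittig olefination with the stabilised ylide should give the E-enone without the enolisable aldehyde ever being concentrated; the alkene geometry is lost again in step 6.

Step 4
Reactants: 7 dimethyl malonate; 8 4-(benzyloxy)benzaldehyde
Product: 9 dimethyl 2-[4-(benzyloxy)benzylidene]malonate
Conditions: piperidine (10 mol %), AcOH (10 mol %), toluene, Dean–Stark, reflux; crystallisation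
Reagents that add atoms: none
Why: Knoevenagel condensation through the iminium ion of the aldehyde, driven by azeotropic water removal; crystallisation removes residual malonate 7, which would otherwise compete as a donor in step 6.

Step 5
Reactants: 9 dimethyl 2-[4-(benzyloxy)benzylidene]malonate
Product: 10 dimethyl 2-[4-(benzyloxy)benzyl]malonate
Conditions: NaBH4 (1 equiv), MeOH–THF, 0 °C; 1 M HCl quench
Reagents that add atoms: none
Why: Conjugate (1,4) hydride reduction of a doubly activated alkylidene malonate, preferred to catalytic hydrogenation because it cannot touch the aryl benzyl ether, and run cold so that the esters are not reduced.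

Step 6
Reactants: 6 (E)-6-[3-(benzyloxy)phenyl]hex-3-en-2-one; 10 dimethyl 2-[4-(benzyloxy)benzyl]malonate
Product: 12 methyl 1-[4-(benzyloxy)benzyl]-6-{2-[3-(benzyloxy)phenyl]ethyl}-2,4-dioxocyclohexane-1-carboxylate (racemic diastereomer mixture), via Michael adduct 11 (not isolated)
Conditions: NaOMe (1.5 equiv), 10 (1.2 equiv), MeOH (concentrated), rt; slow addition of 6, then reflux; cold 1 M HCl to pH 2–3
Reagents that add atoms: none
Why: Methoxide turns 10 into its doubly stabilised tertiary enolate, which adds to the β-carbon of 6 to forge the future arene C1–C2 bond and give keto diester 11; proton exchange then supplies the methyl-ketone enolate, which acylates on one ester carbonyl with loss of methoxide to forge the future C3–C4 bond. The closest known reaction type is the tandem Michael addition–Claisen (Dieckmann-type) condensation of malonates with enones that delivers dimedone and 5-alkylcyclohexane-1,3-diones, 2-alkylmalonates being established though slower donors. The single new ring, the six-membered carbocycle, closes in the favoured 6-(enolendo)-exo-trig mode. The stereocentres C1 and C6 of 12 arise racemic and without a controlling element (which of the two diastereotopic esters is attacked decides C1), which is acceptable because both become sp2 in step 8. The step needs 1,4- over 1,2-addition, secured by the soft, reversibly adding malonate anion, and closure through the methyl rather than the internal enolate, secured because the latter could reach an ester only through a four-membered ring; even a methoxycarbonyl shift by that strained path would end at the same dione 14 after step 7. A full equivalent of base deprotonates the acidic 1,3-dione as it forms, which drains the crowded, reversible Michael equilibrium and masks the C2 ketone against retro-Claisen cleavage.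

Step 7
Reactants: 12 methyl 1-[4-(benzyloxy)benzyl]-6-{2-[3-(benzyloxy)phenyl]ethyl}-2,4-dioxocyclohexane-1-carboxylate
Product: 14 4-[4-(benzyloxy)benzyl]-5-{2-[3-(benzyloxy)phenyl]ethyl}cyclohexane-1,3-dione (racemic diastereomer mixture), via keto acid 13 (not isolated)
Conditions: 2 M aq NaOH (5 equiv), MeOH, reflux; then 6 M HCl to pH 1, 70 °C
Reagents that add atoms: none
Why: Saponification (BAc2) of the methyl ester while the dione is shielded as its enolate, then thermal decarboxylation of β-keto acid 13 through the cyclic six-membered transition state; the C4 centre forms unselectively and is erased in step 8.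

Step 8
Reactants: 14 4-[4-(benzyloxy)benzyl]-5-{2-[3-(benzyloxy)phenyl]ethyl}cyclohexane-1,3-dione
Product: 16 di-O-benzyl gymconopin D (1-{2-[3-(benzyloxy)phenyl]ethyl}-2-[4-(benzyloxy)benzyl]-3,5-dimethoxybenzene), via monomethyl ether 15 (not isolated)
Conditions: I2 (2 equiv), MeOH, reflux; aq Na2S2O3 wash, concentrate; crude with MeI (3 equiv), K2CO3, acetone, reflux
Reagents that add atoms: methanol CO; iodomethane CI
Why: Iodine–methanol oxidative aromatisation, in which HI formed in situ catalyses enol-ether formation and the dienol ether is α-iodinated and loses HI to reach the arene with the unhindered C5 oxygen already methylated; because the carbonyl beside the benzyl group may stop at phenol 15, the crude is driven to one product by a Williamson methylation that leaves any 16 already present unchanged.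

Step 9
Reactants: 16 di-O-benzyl gymconopin D
Product: 17 gymconopin D
Conditions: H2 (1 atm), 10 % Pd/C, EtOAc–MeOH, rt
Reagents that add atoms: none
Why: Catalytic hydrogenolysis of both aryl benzyl ethers; the methyl ethers and the diarylmethane and bibenzyl C–C bonds are inert under these conditions, and any trace of aryl iodide from step 8 would be reduced off as well.

Compound list
1 | 3-(3-hydroxyphenyl)propanoic acid | OC(=O)CCc1cccc(O)c1 | starting material
2 | 3-(3-hydroxyphenyl)propan-1-ol | OCCCc1cccc(O)c1 | intermediate
3 | 3-[3-(benzyloxy)phenyl]propan-1-ol | OCCCc1cccc(OCc2ccccc2)c1 | intermediate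
4 | 1-(triphenylphosphoranylidene)propan-2-one | CC(=O)C=P(c1ccccc1)(c1ccccc1)c1ccccc1 | starting material
5 | 3-[3-(benzyloxy)phenyl]propanal | O=CCCc1cccc(OCc2ccccc2)c1 | intermediate (not isolated)
6 | (E)-6-[3-(benzyloxy)phenyl]hex-3-en-2-one | CC(=O)/C=C/CCc1cccc(OCc2ccccc2)c1 | intermediate
7 | dimethyl malonate | COC(=O)CC(=O)OC | starting material
8 | 4-(benzyloxy)benzaldehyde | O=Cc1ccc(OCc2ccccc2)cc1 | starting material
9 | dimethyl 2-[4-(benzyloxy)benzylidene]malonate | COC(=O)C(=Cc1ccc(OCc2ccccc2)cc1)C(=O)OC | intermediate
10 | dimethyl 2-[4-(benzyloxy)benzyl]malonate | COC(=O)C(Cc1ccc(OCc2ccccc2)cc1)C(=O)OC | intermediate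
11 | dimethyl 2-[4-(benzyloxy)benzyl]-2-{1-[3-(benzyloxy)phenyl]-5-oxohexan-3-yl}malonate (racemic) | COC(=O)C(Cc1ccc(OCc2ccccc2)cc1)(C(=O)OC)C(CCc1cccc(OCc2ccccc2)c1)CC(C)=O | intermediate (not isolated)
12 | methyl 1-[4-(benzyloxy)benzyl]-6-{2-[3-(benzyloxy)phenyl]ethyl}-2,4-dioxocyclohexane-1-carboxylate (racemic, diastereomer mixture) | COC(=O)C1(Cc2ccc(OCc3ccccc3)cc2)C(CCc2cccc(OCc3ccccc3)c2)CC(=O)CC1=O | intermediate
13 | 1-[4-(benzyloxy)benzyl]-6-{2-[3-(benzyloxy)phenyl]ethyl}-2,4-dioxocyclohexane-1-carboxylic acid (racemic, diastereomer mixture) | OC(=O)C1(Cc2ccc(OCc3ccccc3)cc2)C(CCc2cccc(OCc3ccccc3)c2)CC(=O)CC1=O | intermediate (not isolated)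
14 | 4-[4-(benzyloxy)benzyl]-5-{2-[3-(benzyloxy)phenyl]ethyl}cyclohexane-1,3-dione (racemic, diastereomer mixture) | O=C1CC(=O)C(Cc2ccc(OCc3ccccc3)cc2)C(CCc2cccc(OCc3ccccc3)c2)C1 | intermediate
15 | 2-[4-(benzyloxy)benzyl]-3-{2-[3-(benzyloxy)phenyl]ethyl}-5-methoxyphenol | COc1cc(O)c(Cc2ccc(OCc3ccccc3)cc2)c(CCc2cccc(OCc3ccccc3)c2)c1 | intermediate (not isolated)
16 | di-O-benzyl gymconopin D | COc1cc(CCc2cccc(OCc3ccccc3)c2)c(Cc2ccc(OCc3ccccc3)cc2)c(OC)c1 | intermediate
17 | gymconopin D (achiral) | COc1cc(CCc2cccc(O)c2)c(Cc2ccc(O)cc2)c(OC)c1 | target

Total step count: 9. Longest linear sequence: 7 steps (1, 2, 3, 6, 7, 8, 9).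

Steps most likely to fail

Step 6.
- **Risk:** The addition of a tertiary malonate anion to a β-substituted enone is reversible and sterically loaded. Retro-Michael cleavage and base-induced self-condensation of the enone may therefore outrun ring closure.
- **Fallback:** Close the ring with the unhindered donor and bring in the benzyl group afterwards. The fallback sets out from 6 and 7.
- NaOMe in refluxing MeOH should give methyl 6-{2-[3-(benzyloxy)phenyl]ethyl}-2,4-dioxocyclohexane-1-carboxylate F1 by the well-tested unsubstituted Michael–Claisen annulation.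
- The dianion of this compound (LDA, 2.2 equiv, THF, −78 to 0 °C) is then alkylated with one equivalent of commercial 4-(benzyloxy)benzyl bromide (BrCc1ccc(OCc2ccccc2)cc1). Reaction is expected at C1, the last-deprotonated and most nucleophilic site.
- The fallback rejoins the route at 12.

Step 8.
- **Risk:** The three electron-rich rings may undergo nuclear iodination. The accumulating HI may cleave a benzyl ether, and the freed phenol would then be methylated irreversibly. The reaction may also stall at the enol-ether stage.
- **Fallback:** A base-mediated dehydrogenation that uses neither halogen nor strong acid. It sets out from 14.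
- MeOH, HC(OMe)3 and catalytic TsOH etherify the less hindered carbonyl to give 6-[4-(benzyloxy)benzyl]-5-{2-[3-(benzyloxy)phenyl]ethyl}-3-methoxycyclohex-2-en-1-one F2.
- Kinetic α'-deprotonation (LDA, THF, −78 °C) and PhSeBr give 6-[4-(benzyloxy)benzyl]-5-{2-[3-(benzyloxy)phenyl]ethyl}-3-methoxy-6-(phenylselanyl)cyclohex-2-en-1-one F3.
- H2O2 with pyridine in CH2Cl2 at 0 °C forms the corresponding selenoxide, 6-[4-(benzyloxy)benzyl]-5-{2-[3-(benzyloxy)phenyl]ethyl}-3-methoxy-6-(phenylseleninyl)cyclohex-2-en-1-one F4. This should undergo syn-elimination across C5–C6 and enolise.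
- The fallback rejoins the route at 15, which takes the MeI/K2CO3 operation of step 8 to 16.

Step 7.
- **Risk:** Hydroxide must reach an ester carbonyl on a quaternary carbon of an already anionic molecule, so hydrolysis may be sluggish. Forcing it invites ring opening by retro-Claisen attack.
- **Fallback:** Cleave the ester from its other end by Krapcho dealkoxycarbonylation (LiCl, DMSO–H2O, 150 °C). Chloride attacks the unhindered O-methyl carbon in an SN2 sense, and the resulting β-keto carboxylate loses CO2 at that temperature.
- The fallback sets out from 12 and rejoins the route at 14. It makes no compound outside the list (F0).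

Further compounds
F1 | step 6 | methyl 6-{2-[3-(benzyloxy)phenyl]ethyl}-2,4-dioxocyclohexane-1-carboxylate (racemic) | COC(=O)C1C(CCc2cccc(OCc3ccccc3)c2)CC(=O)CC1=O
F2 | step 8 | 6-[4-(benzyloxy)benzyl]-5-{2-[3-(benzyloxy)phenyl]ethyl}-3-methoxycyclohex-2-en-1-one (racemic) | COC1=CC(=O)C(Cc2ccc(OCc3ccccc3)cc2)C(CCc2cccc(OCc3ccccc3)c2)C1
F3 | step 8 | 6-[4-(benzyloxy)benzyl]-5-{2-[3-(benzyloxy)phenyl]ethyl}-3-methoxy-6-(phenylselanyl)cyclohex-2-en-1-one (racemic) | COC1=CC(=O)C(Cc2ccc(OCc3ccccc3)cc2)([Se]c2ccccc2)C(CCc2cccc(OCc3ccccc3)c2)C1
F4 | step 8 | 6-[4-(benzyloxy)benzyl]-5-{2-[3-(benzyloxy)phenyl]ethyl}-3-methoxy-6-(phenylseleninyl)cyclohex-2-en-1-one (racemic) | COC1=CC(=O)C(Cc2ccc(OCc3ccccc3)cc2)([Se](=O)c2ccccc2)C(CCc2cccc(OCc3ccccc3)c2)C1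
F0 | step 7 | none | none
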